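The data were generated by integration with constants of no real substance, noise included.

Take the racemate as the zero of the scale: two mirror-image substrates reacting at equal rates give a product with no excess. The flask is judged by how far it stands from that zero.

| flask | left-handed substrate | right-handed substrate | reagent | free catalyst | racemization catalyst | impurity | remark | time |
|---|---|---|---|---|---|---|---|---|
| summer | 0.25 M | 0.25 M | 4 equiv | 0.2 mol% | 0.39 mol% | 1.6 mM | run made earlier |  |
| dawn | 0.38 M | 0.38 M | 4 equiv | 0.2 mol% | 0.39 mol% | 1.6 mM | run made earlier |  |
| midnight | 0.50 M | 0.50 M | 4 equiv | 0.2 mol% | 0.58 mol% | 1.6 mM | run made earlier |  |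
| flask | 0.50 M | 0.50 M | 4.00 equiv | 0.2 mol% | 0.39 mol% | 1.6 mM |  | 40 h |

| run | time / h | left-handed product / % | right-handed product / % |
|---|---|---|---|
| summer | 2.00 | 2.7 | 0.3 |
| summer | 3.00 | 2.4 | 0.8 |
| summer | 5.00 | 3.0 | 1.1 |
| summer | 8.00 | 5.5 | 1.3 |
| summer | 15.0 | 8.1 | 4.1 |
| summer | 25.0 | 13.6 | 5.7 |
| dawn | 2.00 | 4.0 | 0 |
| dawn | 3.00 | 4.4 | 1.5 |
| dawn | 5.00 | 5.8 | 2.0 |
| dawn | 8.00 | 10.4 | 3.3 |
| dawn | 15.0 | 17.0 | 6.6 |
| dawn | 25.0 | 22.7 | 8.5 |
| midnight | 2.00 | 3.8 | 2.1 |
| midnight | 6.00 | 12.2 | 5.2 |
| midnight | 12.0 | 21.7 | 6.2 |
| midnight | 15.0 | 24.7 | 10.5 |
| midnight | 25.0 | 32.9 | 15.0 |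

(scatter of a reading: 1 percentage point)

- free catalyst is single-handed; left-handed substrate and right-handed substrate are mirror images of each other, charged as a racemate, each of them at the stated concentration
- on the list of suspects stand: reagent + free catalyst + left-handed substrate -> free catalyst + left-handed product; reagent + free catalyst + right-handed substrate -> free catalyst + right-handed product; left-handed substrate + racemization catalyst <-> right-handed substrate + racemization catalyst; racemization catalyst + impurity -> spent catalyst A; reagent + racemization catalyst -> spent catalyst B
- an excess is below zero if the other one leads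

* left-handed product and right-handed product together, in percent of the left-handed substrate and right-handed substrate charged together, at 40 h
* excess of left-handed product over right-handed product in the product at 40 h
* whether the exchange between left-handed substrate and right-handed substrate keeps pace with the reaction: how far the product's excess at 40 h gets from its value without exchange to its value with instant exchange (above 80 % keeps pace, below 20 % hardly takes part, else lags behind)

The pair of substrates is the limiting reagent, so I kept its ledger in percent of the pair charged. From the midnight run at 25.0 h I read 3.01 for the selectivity factor s, the logarithm of [left-handed substrate] over its charge divided by the same logarithm for [right-handed substrate]. It is a reading and carries the scatter. A value of 1 is the racemic zero.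

Instant exchange holds the two substrates equal, so the product ratio stays at s and the excess at 50.1 %. But the midnight ratio read 2.19 at 25.0 h, lower than s, so I did not book instant exchange. That reading does not exclude a slow exchange, and booking none was my assumption. I held the midnight decay of the right-handed substrate steady to 40 h and wrote the flask's books:

right-handed substrate, part of its charge left: 56.5 %
left-handed substrate, the same part raised to s: 18.0 %
left-handed product: 41.0 %
right-handed product: 21.7 %
substrates unreacted: 9.00 % and 28.3 %
product: 62.7 %, excess 30.8 %

The forecast gave 60 %, 33 % and "hardly takes part", on the ground that “Impurity and reagent probably destroy much of the racemization catalyst”. My figures differ a little from its own.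

The flask gave 62.2 %, 31.0 % and hardly takes part.

    reagent + free catalyst + left-handed substrate → free catalyst + left-handed product (k = 0.00711 M⁻² s⁻¹)
    reagent + free catalyst + right-handed substrate → free catalyst + right-handed product (k = 0.00245 M⁻² s⁻¹)
    left-handed substrate + racemization catalyst ⇌ right-handed substrate + racemization catalyst, rate k3*[racemization catalyst]*[left-handed substrate] forward; the back reaction follows from the equilibrium constant (k = 0.00249 M⁻¹ s⁻¹)
    racemization catalyst + impurity → spent catalyst A (k = 0.0856 M⁻¹ s⁻¹)
    reagent + racemization catalyst → spent catalyst B (k = 6.74 × 10⁻⁶ M⁻¹ s⁻¹)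

The exchange got 4.4 % of the way to the instant value, and the flask's racemization catalyst stood at 30.9 % after 4.00 h. What was left of this flask's substrates, 20 % and 56 %, gives s as 2.78. The neighbour flask with 2.40 equiv of reagent kept 71 % of its right-handed substrate, and s from the midnight run then puts its left-handed substrate at 35.4 % of charge, lower than the 39 % it kept, and its excess at 38.0 %. Its excess stood at 38.1 %.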